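The route rests on disconnecting the bond between C2 of the γ-pyranone (C) ring and C1′ of the chromene-fused B ring. The key step exploits the C2–H of a 3-oxygenated chromone: it is the only C–H on the C ring, flanked by ring O1 and the C3 oxygen and vinylogous to the C4 carbonyl, so a zinc amide metalates it selectively. Negishi arylation of this zinc species with a 6-bromo-2,2-dimethyl-2H-chromene then attaches the complete B ring to the finished A/C core in one operation. The chromone precursor already carries the 8-(1,1-dimethylallyl) group, set by Claisen rearrangement of a 7-O-prenyl ether; global deprotection ends the synthesis.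

Key step: step 9

Remark: 5,7-dihydroxychromone (1) is taken as a purchasable catalogue compound; the target is achiral, and the only stereogenic species on the route (epoxide 5) is racemic and drawn as one enantiomer.

Step 1
Reactants: 1 5,7-dihydroxy-4H-chromen-4-one; 2 1-bromo-3-methylbut-2-ene (prenyl bromide)
Product: 3 5-hydroxy-7-[(3-methylbut-2-en-1-yl)oxy]-4H-chromen-4-one
Conditions: K2CO3 (1.2 equiv), acetone, reflux
Reagents that add atoms: none
Why: Williamson etherification should be selective for the more acidic, non-chelated 7-OH because the 5-OH is locked in a hydrogen bond to the C4 carbonyl.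

Step 2
Reactants: 3 5-hydroxy-7-[(3-methylbut-2-en-1-yl)oxy]-4H-chromen-4-one
Product: 4 5-(methoxymethoxy)-7-[(3-methylbut-2-en-1-yl)oxy]-4H-chromen-4-one
Conditions: NaH (1.2 equiv), MOMCl (1.3 equiv), DMF, 0 °C → rt
Reagents that add atoms: chloromethyl methyl ether (MOMCl), COCCl
Why: NaH deprotonates the chelated 5-OH and the phenoxide is alkylated by MOMCl (Williamson-type acetal formation), which gives a base-stable ether and removes the chelate that would otherwise steer the later sigmatropic shift towards C6.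

Step 3
Reactants: 4 5-(methoxymethoxy)-7-[(3-methylbut-2-en-1-yl)oxy]-4H-chromen-4-one
Product: 6 3-hydroxy-5-(methoxymethoxy)-7-[(3-methylbut-2-en-1-yl)oxy]-4H-chromen-4-one, via 2,3-epoxychroman-4-one 5 (not isolated)
Conditions: 30% H2O2, NaOH (0.3 equiv), CH2Cl2/MeOH, 0 °C; crude 5, TsOH·H2O (5 mol %), CH2Cl2, 0 °C → rt
Reagents that add atoms: hydrogen peroxide, OO
Why: Weitz–Scheffer nucleophilic epoxidation should attack only the electron-poor C2=C3 bond (the prenyl alkene is inert to hydroperoxide anion) to give the necessarily cis-fused racemic epoxide, and acid opening of its acetal-like C2–O bond with loss of H-3 re-forms the pyranone as the 3-hydroxychromone, erasing both transient stereocentres.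

Step 4
Reactants: 6 3-hydroxy-5-(methoxymethoxy)-7-[(3-methylbut-2-en-1-yl)oxy]-4H-chromen-4-one
Product: 7 3,5-bis(methoxymethoxy)-7-[(3-methylbut-2-en-1-yl)oxy]-4H-chromen-4-one
Conditions: MOMCl (1.5 equiv), K2CO3, acetone, rt → 40 °C
Reagents that add atoms: chloromethyl methyl ether (MOMCl), COCCl
Why: O-alkylation of the acidic enolic 3-OH under mild carbonate conditions should block C3 and leave C2–H as the only C–H of the pyranone ring.

Step 5
Reactants: 7 3,5-bis(methoxymethoxy)-7-[(3-methylbut-2-en-1-yl)oxy]-4H-chromen-4-one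
Product: 9 3,5-bis(methoxymethoxy)-8-(2-methylbut-3-en-2-yl)-4-oxo-4H-chromen-7-yl benzoate, via 7-hydroxy-8-(2-methylbut-3-en-2-yl)chromone 8 (not isolated)
Conditions: Bz2O (2 equiv), N,N-diethylaniline, 190 °C, sealed tube
Reagents that add atoms: benzoic anhydride, O=C(OC(=O)c1ccccc1)c1ccccc1
Why: The aromatic Claisen rearrangement ([3,3]-sigmatropic, with allyl inversion) should deliver the tertiary carbon to C8, the ortho position favoured when the 5-oxygen is etherified rather than chelated (C4a is blocked, so no para shift is possible), and in situ benzoylation of the freed 7-OH should suppress abnormal-Claisen and cyclisation pathways while installing an ester without α-hydrogens for the later metalation.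

Step 6
Reactants: 10 5-bromo-2-hydroxybenzaldehyde; 11 3-chloro-3-methylbut-1-yne
Product: 12 5-bromo-2-[(2-methylbut-3-yn-2-yl)oxy]benzaldehyde
Conditions: K2CO3, KI (cat.), CuI (cat.), acetone, reflux
Reagents that add atoms: none
Why: Copper-assisted Williamson-type O-alkylation of the phenoxide with the tertiary propargylic chloride should place the 1,1-dimethylpropargyl group on the oxygen para to bromine.

Step 7
Reactants: 12 5-bromo-2-[(2-methylbut-3-yn-2-yl)oxy]benzaldehyde
Product: 14 5-bromo-2-[(2-methylbut-3-yn-2-yl)oxy]phenol, via aryl formate 13 (not isolated)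
Conditions: mCPBA, CH2Cl2, 0 °C → rt; aq. NaHCO3 wash; crude 13, K2CO3 (cat.), MeOH, rt
Reagents that add atoms: mCPBA (3-chloroperoxybenzoic acid), O=C(OO)c1cccc(Cl)c1
Why: Dakin-type Baeyer–Villiger oxidation, with migration of the ortho-alkoxy-substituted aryl group, should turn the formyl group into a formate that mild methanolysis cleaves, so the two catechol oxygens are differentiated unambiguously.

Step 8
Reactants: 14 5-bromo-2-[(2-methylbut-3-yn-2-yl)oxy]phenol
Product: 16 6-bromo-2,2-dimethyl-2H-chromen-8-yl benzoate, via 6-bromo-2,2-dimethyl-2H-chromen-8-ol 15 (not isolated)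
Conditions: N,N-diethylaniline, 160 °C; then Bz2O, DMAP (cat.), rt
Reagents that add atoms: benzoic anhydride, O=C(OC(=O)c1ccccc1)c1ccccc1
Why: Thermal propargyl Claisen rearrangement to the only free ortho carbon, enolisation, 1,5-hydrogen shift and oxa-6π electrocyclisation should build the 2,2-dimethyl-2H-chromene, and the remaining phenol is benzoylated in the same flask.

Step 9
Reactants: 9 3,5-bis(methoxymethoxy)-8-(2-methylbut-3-en-2-yl)-4-oxo-4H-chromen-7-yl benzoate; 16 6-bromo-2,2-dimethyl-2H-chromen-8-yl benzoate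
Product: 18 2-[8-(benzoyloxy)-2,2-dimethyl-2H-chromen-6-yl]-3,5-bis(methoxymethoxy)-8-(2-methylbut-3-en-2-yl)-4-oxo-4H-chromen-7-yl benzoate, via 2-chlorozincio chromone 17 (not isolated)
Conditions: TMPZnCl·LiCl (1.1 equiv), THF, 25 °C; then 16 (0.9 equiv), Pd(OAc)2 (2 mol %), SPhos (4 mol %), 50 °C
Reagents that add atoms: none
Why: The hindered zinc amide should remove the C2–H of the pyranone ring, the most acidic C–H of 9 because it lies between ring O1 and the C3 oxygen and is vinylogous to the C4 carbonyl, to give heteroaryl zinc 17; oxidative addition of Pd(0)/SPhos into the C–Br bond of 16, transmetalation and reductive elimination then form the C2–C1′ bond. The closest known reaction type is the C2-zincation of chromones with TMP-zinc bases followed by Negishi arylation to flavones. No ring is closed and no stereocentre is created. The step needs site-selective metalation and chemoselective coupling: C3 is blocked by its MOM ether, the aromatic C6–H and the vinyl groups are far less acidic, both esters are benzoates without α-hydrogens and are tolerated by the weakly nucleophilic zinc species, and palladium inserts into the unhindered aryl C–Br bond in preference to any other bond present.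

Step 10
Reactants: 18 2-[8-(benzoyloxy)-2,2-dimethyl-2H-chromen-6-yl]-3,5-bis(methoxymethoxy)-8-(2-methylbut-3-en-2-yl)-4-oxo-4H-chromen-7-yl benzoate
Product: 20 Broussonol A, via 3,5-bis(methoxymethoxy) diphenol 19 (not isolated)
Conditions: K2CO3 (2.5 equiv), MeOH, argon, 0 °C → rt; then 3 M aq. HCl to pH 1, 40 °C
Reagents that add atoms: none
Why: Carbonate-mediated methanolysis (transesterification) should cleave both aryl benzoates, and brief methanolic HCl should then cleave the two carbonyl-flanked MOM acetals under conditions mild enough for the chromene and the 1,1-dimethylallyl group.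

Compound list
1 | 5,7-dihydroxy-4H-chromen-4-one | O=c1ccoc2cc(O)cc(O)c12 | starting material
2 | 1-bromo-3-methylbut-2-ene (prenyl bromide) | CC(C)=CCBr | starting material
3 | 5-hydroxy-7-[(3-methylbut-2-en-1-yl)oxy]-4H-chromen-4-one | CC(C)=CCOc1cc(O)c2c(=O)ccoc2c1 | intermediate
4 | 5-(methoxymethoxy)-7-[(3-methylbut-2-en-1-yl)oxy]-4H-chromen-4-one | COCOc1cc(OCC=C(C)C)cc2occc(=O)c12 | intermediate
5 | rac-cis-2,3-epoxy-5-(methoxymethoxy)-7-[(3-methylbut-2-en-1-yl)oxy]chroman-4-one (oxirane fused across C2–C3) | COCOc1cc(OCC=C(C)C)cc2O[C@@H]3O[C@@H]3C(=O)c12 | intermediate (not isolated)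
6 | 3-hydroxy-5-(methoxymethoxy)-7-[(3-methylbut-2-en-1-yl)oxy]-4H-chromen-4-one | COCOc1cc(OCC=C(C)C)cc2occ(O)c(=O)c12 | intermediate
7 | 3,5-bis(methoxymethoxy)-7-[(3-methylbut-2-en-1-yl)oxy]-4H-chromen-4-one | COCOc1coc2cc(OCC=C(C)C)cc(OCOC)c2c1=O | intermediate
8 | 7-hydroxy-3,5-bis(methoxymethoxy)-8-(2-methylbut-3-en-2-yl)-4H-chromen-4-one | COCOc1coc2c(C(C)(C)C=C)c(O)cc(OCOC)c2c1=O | intermediate (not isolated)
9 | 3,5-bis(methoxymethoxy)-8-(2-methylbut-3-en-2-yl)-4-oxo-4H-chromen-7-yl benzoate | COCOc1coc2c(C(C)(C)C=C)c(OC(=O)c3ccccc3)cc(OCOC)c2c1=O | intermediate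
10 | 5-bromo-2-hydroxybenzaldehyde | O=Cc1cc(Br)ccc1O | starting material
11 | 3-chloro-3-methylbut-1-yne | C#CC(C)(C)Cl | starting material
12 | 5-bromo-2-[(2-methylbut-3-yn-2-yl)oxy]benzaldehyde | C#CC(C)(C)Oc1ccc(Br)cc1C=O | intermediate
13 | 5-bromo-2-[(2-methylbut-3-yn-2-yl)oxy]phenyl formate | C#CC(C)(C)Oc1ccc(Br)cc1OC=O | intermediate (not isolated)
14 | 5-bromo-2-[(2-methylbut-3-yn-2-yl)oxy]phenol | C#CC(C)(C)Oc1ccc(Br)cc1O | intermediate
15 | 6-bromo-2,2-dimethyl-2H-chromen-8-ol | CC1(C)C=Cc2cc(Br)cc(O)c2O1 | intermediate (not isolated)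
16 | 6-bromo-2,2-dimethyl-2H-chromen-8-yl benzoate | CC1(C)C=Cc2cc(Br)cc(OC(=O)c3ccccc3)c2O1 | intermediate
17 | [7-(benzoyloxy)-3,5-bis(methoxymethoxy)-8-(2-methylbut-3-en-2-yl)-4-oxo-4H-chromen-2-yl]zinc chloride (LiCl complex) | COCOc1c([Zn]Cl)oc2c(C(C)(C)C=C)c(OC(=O)c3ccccc3)cc(OCOC)c2c1=O | intermediate (not isolated)
18 | 2-[8-(benzoyloxy)-2,2-dimethyl-2H-chromen-6-yl]-3,5-bis(methoxymethoxy)-8-(2-methylbut-3-en-2-yl)-4-oxo-4H-chromen-7-yl benzoate | COCOc1c(-c2cc(OC(=O)c3ccccc3)c3OC(C)(C)C=Cc3c2)oc2c(C(C)(C)C=C)c(OC(=O)c3ccccc3)cc(OCOC)c2c1=O | intermediate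
19 | 7-hydroxy-2-(8-hydroxy-2,2-dimethyl-2H-chromen-6-yl)-3,5-bis(methoxymethoxy)-8-(2-methylbut-3-en-2-yl)-4H-chromen-4-one | COCOc1c(-c2cc(O)c3OC(C)(C)C=Cc3c2)oc2c(C(C)(C)C=C)c(O)cc(OCOC)c2c1=O | intermediate (not isolated)
20 | Broussonol A: 3,5,7-trihydroxy-2-(8-hydroxy-2,2-dimethyl-2H-chromen-6-yl)-8-(2-methylbut-3-en-2-yl)-4H-chromen-4-one | C=CC(C)(C)c1c(O)cc(O)c2c(=O)c(O)c(-c3cc(O)c4c(c3)C=CC(C)(C)O4)oc12 | target

Total step count: 10 steps.
Longest linear sequence: 7 steps (steps 1, 2, 3, 4, 5, 9, 10); the B-ring fragment takes steps 6–8.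

Steps most likely to fail

Step 9. Transmetalation of the electron-poor, oxygen-flanked 2-chromonyl zinc to palladium may be slow, so that protodezincation and reductive homocoupling of the bromide outrun cross-coupling. The fallback reverses the polarity of the partners. It sets out from 9 and 16. Zincation of 9 as in step 9 (through 17), quenched with iodine instead of being coupled, should give 2-iodo-3,5-bis(methoxymethoxy)-8-(2-methylbut-3-en-2-yl)-4-oxo-4H-chromen-7-yl benzoate F1. Miyaura borylation of 16 (B2pin2, Pd(dppf)Cl2, KOAc, dioxane, 80 °C) should give 2,2-dimethyl-6-(4,4,5,5-tetramethyl-1,3,2-dioxaborolan-2-yl)-2H-chromen-8-yl benzoate F2. Suzuki–Miyaura coupling of F1 with F2 (Pd(dppf)Cl2, anhydrous K3PO4, dioxane, 70 °C) comes back to the route at 18.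

Step 5. The sigmatropic shift may lose site control (migration to C6), or the ortho-dienone may rearrange further before the phenol is trapped. The fallback treats the prenyl ether only as a protecting group and installs the tertiary allyl group by halogenation and cross-coupling. It sets out from 7. Pd(0)-catalysed transfer of the prenyl group to morpholine (Pd(PPh3)4, morpholine, THF) should free 7-hydroxy-3,5-bis(methoxymethoxy)-4H-chromen-4-one F3. Electrophilic iodination ortho to the phenol at C8 (NIS, MeCN, 0 °C), the position attacked when the 5-oxygen is etherified, should give 7-hydroxy-8-iodo-3,5-bis(methoxymethoxy)-4H-chromen-4-one F4. Ligand-controlled γ-selective Suzuki–Miyaura allylation of F4 with prenylboronic acid pinacol ester (Pd catalyst, K3PO4, aqueous THF) forms the aryl–C(CH3)2 bond and comes back to the route at 8, which is benzoylated to 9 as in the second stage of step 5.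

Step 3. Hydroxide or hydroperoxide attack at C2 may open the pyranone ring faster than the epoxide closes on this electron-rich enone, and the acid isomerisation may erode the MOM and prenyl ethers. The fallback replaces epoxidation by hypervalent-iodine α-hydroxylation. It sets out from 4. PhI(OAc)2, KOH, MeOH at 0 °C (methoxide adds to C2, the enolate is oxidised at C3) should give racemic cis-2,4,4-trimethoxy-5-(methoxymethoxy)-7-[(3-methylbut-2-en-1-yl)oxy]chroman-3-ol F5. Dilute HCl in acetone at rt hydrolyses the ketal, eliminates methanol across C2–C3 and removes the 5-O-MOM group, giving 3,5-dihydroxy-7-[(3-methylbut-2-en-1-yl)oxy]-4H-chromen-4-one F6. Double MOM protection of F6 (NaH, excess MOMCl, DMF) comes back to the route at 7.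

Further compounds
F1 | step 9 | 2-iodo-3,5-bis(methoxymethoxy)-8-(2-methylbut-3-en-2-yl)-4-oxo-4H-chromen-7-yl benzoate | COCOc1c(I)oc2c(C(C)(C)C=C)c(OC(=O)c3ccccc3)cc(OCOC)c2c1=O
F2 | step 9 | 2,2-dimethyl-6-(4,4,5,5-tetramethyl-1,3,2-dioxaborolan-2-yl)-2H-chromen-8-yl benzoate | CC1(C)C=Cc2cc(B3OC(C)(C)C(C)(C)O3)cc(OC(=O)c3ccccc3)c2O1
F3 | step 5 | 7-hydroxy-3,5-bis(methoxymethoxy)-4H-chromen-4-one | COCOc1coc2cc(O)cc(OCOC)c2c1=O
F4 | step 5 | 7-hydroxy-8-iodo-3,5-bis(methoxymethoxy)-4H-chromen-4-one | COCOc1coc2c(I)c(O)cc(OCOC)c2c1=O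
F5 | step 3 | rac-cis-2,4,4-trimethoxy-5-(methoxymethoxy)-7-[(3-methylbut-2-en-1-yl)oxy]chroman-3-ol | COCOc1cc(OCC=C(C)C)cc2O[C@@H](OC)[C@@H](O)C(OC)(OC)c12
F6 | step 3 | 3,5-dihydroxy-7-[(3-methylbut-2-en-1-yl)oxy]-4H-chromen-4-one | CC(C)=CCOc1cc(O)c2c(=O)c(O)coc2c1
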